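Ring A (C4a, C5, C6, C7, C8, C8a) is a fully substituted phloroglucinol: oxygen on C5, C7 and C8a alternates with carbon on C6, C8 and C4a. It is therefore disconnected into a vinylketene (C5, C8, C8a, C4a) and an ynol ether (C6, C7). A photochemical Wolff rearrangement–benzannulation joins a chiral 6-(α-diazoacyl)-2-aryl-2,3-dihydro-4H-pyran-4-one, which already holds ring C, the S centre at C2 and the C8 prenyl group, to a prenylated silyl ynol ether; one operation forms C8–C8a, C5–C6, C7–C8 and C4a–C5 and delivers all six substituents of ring A. The pyranone comes from an asymmetric hetero-Diels–Alder reaction; global desilylation finishes.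

Key step: step 8

Remarks
- Numbering: flavanone numbers are used throughout (O1, C2, C3, C4, C4a, C5 to C8, C8a), also in the pyranone intermediates, where pyranone C5 is C4a and pyranone C6 is C8a. Ring A is the phloroglucinol ring, ring C the pyranone ring.
- Abbreviations: Ar = 4-(triisopropylsilyloxy)phenyl; TIPS = triisopropylsilyl; TMS = trimethylsilyl; TES = triethylsilyl; MOM = methoxymethyl; prenyl = 3-methylbut-2-enyl.
- Structures: target, diazoketone, ynol ether and benzannulation product are mutually consistent (C2 is S in all; diazoketone plus ynol ether minus N2 equals the product), so nothing needed correction.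
- Assumption: (S)-BINOL is taken to direct attack to the Si face of the aryl aldehyde, by analogy with BINOL–titanium additions to aromatic aldehydes. If the sense proves opposite, (R)-BINOL is used.
- Design of the precursor:
  - The side chain is attached by palladium-catalysed acylation of an alkylzinc reagent, not by a polar organometallic addition to an ester or amide, because the C4 carbonyl and C6 of the pyranone are electrophilic.
  - The aryl oxygen stays silylated to the end, so C2 cannot racemise through a quinone methide.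
  - Both prenyl groups enter only after the single strongly acidic operation (step 3).

Step 1
Reactants: 1 4-hydroxybenzaldehyde
Product: 2 4-(triisopropylsilyloxy)benzaldehyde
Conditions: TIPSCl, imidazole, DMF, 20 °C
Reagents that add atoms: chlorotriisopropylsilane, CC(C)[Si](Cl)(C(C)C)C(C)C
Why: Imidazole-promoted O-silylation of the phenol (silyl ether formation) is selective and gives a bulky aryl silyl ether that should survive the Lewis acid, trifluoroacetic acid, organozinc, amide base and light used later and that leaves together with the C7 silyl group in the last step.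

Step 2
Reactants: 3 ethyl 2,4-dioxopentanoate
Product: 4 ethyl (2Z)-2,4-bis(trimethylsilyloxy)penta-2,4-dienoate
Conditions: Me3SiOTf (2.2 equiv), Et3N (2.6 equiv), Et2O, 0 → 20 °C; filtered under argon, used crude
Reagents that add atoms: trimethylsilyl trifluoromethanesulfonate, C[Si](C)(C)OS(=O)(=O)C(F)(F)F
Why: Double enol silylation of the 1,3-dicarbonyl unit (soft enolisation with a silyl triflate and an amine) should give the 1,3-bis(silyloxy)diene, since after silylation of the chelated C2 enol the only remaining acidic hydrogens are those of the terminal methyl group.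

Step 3
Reactants: 2 4-(triisopropylsilyloxy)benzaldehyde; 4 ethyl (2Z)-2,4-bis(trimethylsilyloxy)penta-2,4-dienoate
Product: 6 ethyl (2S)-2-Ar-4-oxo-3,4-dihydro-2H-pyran-6-carboxylate, via silylated aldol adduct 5 (not isolated)
Conditions: (S)-BINOL (20 mol %), Ti(OiPr)4 (10 mol %), 4 Å molecular sieves, Et2O, −20 °C; then CF3CO2H, CH2Cl2, 0 °C
Reagents that add atoms: none
Why: Catalytic asymmetric hetero-Diels–Alder reaction by the Mukaiyama aldol–cyclisation pathway: the BINOL–titanium complex activates the aldehyde and is expected to expose its Si face to the terminal CH2 of the diene, which sets C2 as S, and trifluoroacetic acid then closes the ring by oxa-Michael addition–elimination of silanol at the ester-bearing carbon without breaking the C2–O bond.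

Step 4
Reactants: 6 ethyl (2S)-2-Ar-4-oxo-3,4-dihydro-2H-pyran-6-carboxylate
Product: 7 (2S)-2-Ar-4-oxo-3,4-dihydro-2H-pyran-6-carboxylic acid
Conditions: Me3SnOH (4 equiv), ClCH2CH2Cl, 70 °C; 1 M HCl wash
Reagents that add atoms: trimethyltin hydroxide, C[Sn](C)(C)O
Why: Ester hydrolysis with trimethyltin hydroxide runs under near-neutral conditions, so that free hydroxide cannot attack C6 of the β-alkoxy enone, open the ring by retro-aldol cleavage or strip the aryl silyl ether, and C2 is not touched.

Step 5
Reactants: 7 (2S)-2-Ar-4-oxo-3,4-dihydro-2H-pyran-6-carboxylic acid; 8 5-bromo-2-methylpent-2-ene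
Product: 11 (2S)-2-Ar-6-(5-methylhex-4-enoyl)-2,3-dihydro-4H-pyran-4-one, via acid chloride 9 (not isolated), via homoprenylzinc bromide 10 (not isolated)
Conditions: 7, (COCl)2, DMF (cat.), CH2Cl2, 0 → 20 °C, evaporation; separately 8, Zn dust, LiCl, THF, 50 °C; combined with Pd(PPh3)4 (5 mol %), THF, 0 → 20 °C
Reagents that add atoms: none
Why: Negishi acylation: the acid chloride adds oxidatively to zerovalent palladium and the alkylzinc bromide, made by zinc insertion into the primary bromide, transfers its alkyl group only at the acylpalladium stage, whereas an organomagnesium or organolithium reagent would also attack the C4 carbonyl and C6 of the pyranone.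

Step 6
Reactants: 11 (2S)-2-Ar-6-(5-methylhex-4-enoyl)-2,3-dihydro-4H-pyran-4-one
Product: 13 (2S)-2-Ar-6-(2-diazo-5-methylhex-4-enoyl)-2,3-dihydro-4H-pyran-4-one, via trifluoroacetyl diketone 12 (not isolated)
Conditions: LiN(SiMe3)2 (1.1 equiv), THF, −78 °C; CF3CO2CH2CF3, −78 °C; dilute HCl wash, crude; then 4-AcNHC6H4SO2N3, Et3N, H2O (1 equiv), MeCN, 20 °C
Reagents that add atoms: 4-acetamidobenzenesulfonyl azide, CC(=O)Nc1ccc(cc1)S(=O)(=O)N=[N+]=[N-]
Why: Detrifluoroacetylative diazo transfer (a deacylative Regitz reaction): the unhindered and more acidic side-chain CH2 is enolised at −78 °C and trifluoroacetylated, and the sulfonyl azide then transfers N2 to the doubly activated carbon with loss of the trifluoroacetyl group as an N-acylsulfonamide under an amine base too weak to enolise C3 or to disturb C2.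

Step 7
Reactants: 14 ethyl 4-methylpent-3-enoate
Product: 17 triisopropyl[(5-methylhex-4-en-1-yn-1-yl)oxy]silane, via dibromoketone enolate 15 (not isolated), via lithium ynolate 16 (not isolated)
Conditions: CH2Br2, lithium 2,2,6,6-tetramethylpiperidide, THF, −78 °C, then 14; LiN(SiMe3)2; n-BuLi, −78 → 0 °C; TIPSCl, −78 → 20 °C
Reagents that add atoms: dibromomethane, BrCBr; chlorotriisopropylsilane, CC(C)[Si](Cl)(C(C)C)C(C)C
Why: Kowalski ester homologation: bromine–lithium exchange on the dibromoketone enolate triggers 1,2-migration of the alkyl group to the carbenoid carbon to give the lithium ynolate, which the bulky chlorosilane silylates on oxygen to the isolable triisopropylsilyl ynol ether.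

Step 8
Reactants: 13 (2S)-2-Ar-6-(2-diazo-5-methylhex-4-enoyl)-2,3-dihydro-4H-pyran-4-one; 17 triisopropyl[(5-methylhex-4-en-1-yn-1-yl)oxy]silane
Product: 21 (2S)-5-hydroxy-6,8-bis(3-methylbut-2-enyl)-7-(triisopropylsilyloxy)-2-[4-(triisopropylsilyloxy)phenyl]chroman-4-one, via vinylketene 18 (not isolated), via cyclobutenone 19 (not isolated), via dienylketene 20 (not isolated)
Conditions: 17 (2 equiv), degassed ClCH2CH2Cl (0.2 M), hν (365 nm LED), 20 °C until N2 evolution ends; then 80 °C in the dark
Reagents that add atoms: none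
Why: Proposed new method: Irradiation of the diazoketone expels N2 with 1,2-shift of C8a from the acyl carbon to the diazo carbon (photochemical Wolff rearrangement, forming C8–C8a), and the resulting prenyl(vinyl)ketene 18 is captured by the ynol ether in a regioselective (2+2) cycloaddition in which the nucleophilic alkyne carbon bonds to the ketene carbonyl carbon (C6–C5) and the oxygen-bearing carbon to C8 (C7–C8), giving cyclobutenone 19. Under light or on warming 19 opens by 4π electrocyclic cleavage of its C5–C8 bond to dienylketene 20, and ring A is closed by thermal 6π electrocyclisation between the ketene carbon C5 and C4a, after which the cyclohexadienone tautomerises (hydrogen from C4a to O5) to the hydrogen-bonded C5 phenol. The closest known reaction is the Danheiser benzannulation in its photochemical diazoketone version with siloxyalkynes, which gives resorcinol monosilyl ethers; what is new is that the vinyl unit C8a=C4a is the double bond of a 2,3-dihydro-4H-pyran-4-one (a vinylogous ester) and that the diazo carbon carries an alkyl group. No stereocentre is formed, since the quaternary centre of 19 is lost on ring opening and C2 is remote and not enolisable under these neutral conditions. The regiochemistry needed is secured by the polarisation of the ynol ether, and the Wolff shift has to beat 1,2-hydrogen migration from the prenyl CH2, which is favoured by direct excitation of the s-cis diazoketone (loss of N2 concerted with migration) and by the absence of metal catalysts. The pyranone ring holds the C4 carbonyl trans to the ketene across C8a=C4a so that the ketene cannot collapse to an α-pyrone, C4a is the nucleophilic α-carbon of the vinylogous ester and thus matched to the electrophilic ketene carbon in the closure, and light of 365 nm or longer addresses the conjugated diazoketone while the simple enone and aryl ether chromophores of the products absorb little.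

Step 9
Reactants: 21 (2S)-5-hydroxy-6,8-bis(3-methylbut-2-enyl)-7-(triisopropylsilyloxy)-2-[4-(triisopropylsilyloxy)phenyl]chroman-4-one
Product: 22 (2S)-5,7-dihydroxy-2-(4-hydroxyphenyl)-6,8-bis(3-methylbut-2-enyl)chroman-4-one (6,8-diprenylnaringenin)
Conditions: Bu4NF (3 equiv), AcOH (3 equiv), THF, 0 °C
Reagents that add atoms: none
Why: Fluoride cleavage of both aryl silyl ethers, buffered with acetic acid so that no phenoxide (which could open ring C through a quinone methide and racemise C2) and no strong acid (which could cyclise a prenyl group onto a neighbouring phenol) is present.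

Compound list
1 | 4-hydroxybenzaldehyde | O=Cc1ccc(O)cc1 | starting material
2 | 4-(triisopropylsilyloxy)benzaldehyde | O=Cc1ccc(O[Si](C(C)C)(C(C)C)C(C)C)cc1 | intermediate
3 | ethyl 2,4-dioxopentanoate | CCOC(=O)C(=O)CC(C)=O | starting material
4 | ethyl (2Z)-2,4-bis(trimethylsilyloxy)penta-2,4-dienoate | CCOC(=O)/C(O[Si](C)(C)C)=C/C(=C)O[Si](C)(C)C | intermediate
5 | ethyl (2Z,6S)-4-oxo-6-[4-(triisopropylsilyloxy)phenyl]-2,6-bis(trimethylsilyloxy)hex-2-enoate | CCOC(=O)/C(O[Si](C)(C)C)=C/C(=O)C[C@@H](c1ccc(O[Si](C(C)C)(C(C)C)C(C)C)cc1)O[Si](C)(C)C | intermediate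
6 | ethyl (2S)-4-oxo-2-[4-(triisopropylsilyloxy)phenyl]-3,4-dihydro-2H-pyran-6-carboxylate | CCOC(=O)C1=CC(=O)C[C@@H](c2ccc(O[Si](C(C)C)(C(C)C)C(C)C)cc2)O1 | intermediate
7 | (2S)-4-oxo-2-[4-(triisopropylsilyloxy)phenyl]-3,4-dihydro-2H-pyran-6-carboxylic acid | OC(=O)C1=CC(=O)C[C@@H](c2ccc(O[Si](C(C)C)(C(C)C)C(C)C)cc2)O1 | intermediate
8 | 5-bromo-2-methylpent-2-ene | CC(C)=CCCBr | starting material
9 | (2S)-4-oxo-2-[4-(triisopropylsilyloxy)phenyl]-3,4-dihydro-2H-pyran-6-carbonyl chloride | ClC(=O)C1=CC(=O)C[C@@H](c2ccc(O[Si](C(C)C)(C(C)C)C(C)C)cc2)O1 | intermediate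
10 | (4-methylpent-3-en-1-yl)zinc bromide | CC(C)=CCC[Zn]Br | intermediate
11 | (2S)-6-(5-methylhex-4-enoyl)-2-[4-(triisopropylsilyloxy)phenyl]-2,3-dihydro-4H-pyran-4-one | CC(C)=CCCC(=O)C1=CC(=O)C[C@@H](c2ccc(O[Si](C(C)C)(C(C)C)C(C)C)cc2)O1 | intermediate
12 | (2S)-6-[5-methyl-2-(trifluoroacetyl)hex-4-enoyl]-2-[4-(triisopropylsilyloxy)phenyl]-2,3-dihydro-4H-pyran-4-one (side-chain centre undefined, enolised) | CC(C)=CCC(C(=O)C(F)(F)F)C(=O)C1=CC(=O)C[C@@H](c2ccc(O[Si](C(C)C)(C(C)C)C(C)C)cc2)O1 | intermediate
13 | (2S)-6-(2-diazo-5-methylhex-4-enoyl)-2-[4-(triisopropylsilyloxy)phenyl]-2,3-dihydro-4H-pyran-4-one | CC(C)=CCC(=[N+]=[N-])C(=O)C1=CC(=O)C[C@@H](c2ccc(O[Si](C(C)C)(C(C)C)C(C)C)cc2)O1 | intermediate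
14 | ethyl 4-methylpent-3-enoate | CCOC(=O)CC=C(C)C | starting material
15 | lithium 1,1-dibromo-5-methylhexa-1,4-dien-2-olate | [Li]OC(=C(Br)Br)CC=C(C)C | intermediate
16 | lithium 5-methylhex-4-en-1-yn-1-olate | [Li]OC#CCC=C(C)C | intermediate
17 | triisopropyl[(5-methylhex-4-en-1-yn-1-yl)oxy]silane | CC(C)=CCC#CO[Si](C(C)C)(C(C)C)C(C)C | intermediate
18 | 2-(3-methylbut-2-enyl)-2-[(2S)-4-oxo-2-[4-(triisopropylsilyloxy)phenyl]-3,4-dihydro-2H-pyran-6-yl]ethen-1-one (vinylketene) | CC(C)=CCC(=C=O)C1=CC(=O)C[C@@H](c2ccc(O[Si](C(C)C)(C(C)C)C(C)C)cc2)O1 | intermediate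
19 | 2,4-bis(3-methylbut-2-enyl)-4-[(2S)-4-oxo-2-[4-(triisopropylsilyloxy)phenyl]-3,4-dihydro-2H-pyran-6-yl]-3-(triisopropylsilyloxy)cyclobut-2-en-1-one (either configuration at the ring carbon C4) | CC(C)=CCC1=C(O[Si](C(C)C)(C(C)C)C(C)C)C(CC=C(C)C)(C1=O)C3=CC(=O)C[C@@H](c2ccc(O[Si](C(C)C)(C(C)C)C(C)C)cc2)O3 | intermediate
20 | (3E)-2,4-bis(3-methylbut-2-enyl)-4-[(2S)-4-oxo-2-[4-(triisopropylsilyloxy)phenyl]-3,4-dihydro-2H-pyran-6-yl]-3-(triisopropylsilyloxy)buta-1,3-dien-1-one (dienylketene, ketene and pyranonyl cis) | CC(C)=CCC(=C=O)/C(O[Si](C(C)C)(C(C)C)C(C)C)=C(CC=C(C)C)\C1=CC(=O)C[C@@H](c2ccc(O[Si](C(C)C)(C(C)C)C(C)C)cc2)O1 | intermediate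
21 | (2S)-5-hydroxy-6,8-bis(3-methylbut-2-enyl)-7-(triisopropylsilyloxy)-2-[4-(triisopropylsilyloxy)phenyl]chroman-4-one | CC(C)=CCc1c(O[Si](C(C)C)(C(C)C)C(C)C)c(CC=C(C)C)c2c(c1O)C(=O)C[C@@H](c1ccc(O[Si](C(C)C)(C(C)C)C(C)C)cc1)O2 | intermediate
22 | (2S)-5,7-dihydroxy-2-(4-hydroxyphenyl)-6,8-bis(3-methylbut-2-enyl)chroman-4-one (6,8-diprenylnaringenin) | CC(C)=CCc1c(O)c(CC=C(C)C)c2c(c1O)C(=O)C[C@@H](c1ccc(O)cc1)O2 | target

Total step count: 9
Longest linear sequence: 7 steps (steps 1, 3, 4, 5, 6, 8, 9)

Steps most likely to fail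

Step 8. The excited diazoketone may lose N2 to a free carbene that undergoes 1,2-hydrogen shift to a dienone instead of the Wolff migration. The ketene may be consumed by dimerisation or adventitious water before the ynol ether captures it. The enone may enter a photocycloaddition with the electron-rich alkyne. Silyl migration between O7 and O5 would not matter, since step 9 removes both groups.

The fallback gives up the benzannulation and takes ring A from a preformed phloroglucinol by known flavanone chemistry. It sets out from 1 and comes back at 22.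
- 1 is protected (MOMCl, iPr2NEt, CH2Cl2) to 4-(methoxymethoxy)benzaldehyde F1.
- 2,4,6-Trihydroxyacetophenone is C-prenylated twice (prenyl bromide, aqueous KOH, 0 °C; known but low-yielding) to 1-[2,4,6-trihydroxy-3,5-bis(3-methylbut-2-enyl)phenyl]ethanone F2.
- Its two non-chelated hydroxyls are protected (MOMCl, iPr2NEt) to 1-[2-hydroxy-4,6-bis(methoxymethoxy)-3,5-bis(3-methylbut-2-enyl)phenyl]ethanone F3.
- Claisen–Schmidt condensation of F3 with F1 (KOH, EtOH/H2O, 20 °C) should give the chalcone (E)-1-[2-hydroxy-4,6-bis(methoxymethoxy)-3,5-bis(3-methylbut-2-enyl)phenyl]-3-[4-(methoxymethoxy)phenyl]prop-2-en-1-one F4.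
- Dilute HCl in MeOH removes the three acetals, and NaOAc in refluxing EtOH closes ring C by oxa-Michael addition to racemic 6,8-diprenylnaringenin F5.
- Preparative HPLC on a polysaccharide carbamate chiral phase then separates the enantiomers and delivers 22.

Step 6. Enolisation may not be selective for the side-chain CH2. Deprotonation at C3 would put the diazo group on the ring and could open the ring by β-elimination of O1, which erodes the configuration at C2.

The fallback assembles the activated 1,3-dicarbonyl unit by C–C bond formation, so that no enolate of the pyranone ketone is ever made. It sets out from 7 (through 9) and 8 and comes back at 13.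
- The Grignard reagent of 8 (Mg, THF) is formylated with N-formylmorpholine (Bouveault aldehyde synthesis) to 5-methylhex-4-enal F6.
- Morpholine and K2CO3 convert it into the enamine 4-[(1E)-5-methylhexa-1,4-dien-1-yl]morpholine F7.
- Acid chloride 9, made from 7 as in step 5, acylates F7 at carbon (Et3N, CH2Cl2, −20 °C; Stork enamine acylation).
- Mild aqueous acid hydrolysis should give the α-formyl ketone 5-methyl-2-{[(2S)-4-oxo-2-[4-(triisopropylsilyloxy)phenyl]-3,4-dihydro-2H-pyran-6-yl]carbonyl}hex-4-enal F8.
- Deformylative Regitz diazo transfer (4-AcNHC6H4SO2N3, Et3N, MeCN, 0 → 20 °C) then gives 13.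

Step 3. Facial selectivity may be poor or the addition sluggish, because the ester-bearing bis(silyloxy)diene is a weaker nucleophile than the dienes for which the catalyst is established. The diene may also be desilylated prematurely.

The fallback sets the carbinol centre first with a stoichiometric chiral reagent and builds the diketo ester stepwise. It sets out from 2 and comes back at 6.
- Brown allylation of 2 with B-methallyldiisopinocampheylborane (Et2O, −78 °C; ethanolamine work-up) should give (1S)-3-methyl-1-[4-(triisopropylsilyloxy)phenyl]but-3-en-1-ol F9. The antipode that attacks the Si face is used, expected to be the one derived from (+)-α-pinene.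
- TESCl and imidazole give its silyl ether (1S)-3-methyl-1-(triethylsilyloxy)-1-[4-(triisopropylsilyloxy)phenyl]but-3-ene F10.
- Lemieux–Johnson cleavage (OsO4 cat., NaIO4, 2,6-lutidine, dioxane/H2O) gives (4S)-4-(triethylsilyloxy)-4-[4-(triisopropylsilyloxy)phenyl]butan-2-one F11.
- Claisen condensation at the methyl group (LiN(SiMe3)2, THF, −78 °C; diethyl oxalate) gives ethyl (2Z,6S)-2-hydroxy-4-oxo-6-(triethylsilyloxy)-6-[4-(triisopropylsilyloxy)phenyl]hex-2-enoate F12.
- CF3CO2H in CH2Cl2 at 0 °C removes the triethylsilyl group and cyclodehydrates to 6 with the C2–O bond intact.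

Further compounds
F1 | step 8 | 4-(methoxymethoxy)benzaldehyde | COCOc1ccc(C=O)cc1
F2 | step 8 | 1-[2,4,6-trihydroxy-3,5-bis(3-methylbut-2-enyl)phenyl]ethanone | CC(=O)c1c(O)c(CC=C(C)C)c(O)c(CC=C(C)C)c1O
F3 | step 8 | 1-[2-hydroxy-4,6-bis(methoxymethoxy)-3,5-bis(3-methylbut-2-enyl)phenyl]ethanone | CC(=O)c1c(O)c(CC=C(C)C)c(OCOC)c(CC=C(C)C)c1OCOC
F4 | step 8 | (E)-1-[2-hydroxy-4,6-bis(methoxymethoxy)-3,5-bis(3-methylbut-2-enyl)phenyl]-3-[4-(methoxymethoxy)phenyl]prop-2-en-1-one | COCOc1ccc(/C=C/C(=O)c2c(O)c(CC=C(C)C)c(OCOC)c(CC=C(C)C)c2OCOC)cc1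
F5 | step 8 | racemic 5,7-dihydroxy-2-(4-hydroxyphenyl)-6,8-bis(3-methylbut-2-enyl)chroman-4-one | CC(C)=CCc1c(O)c(CC=C(C)C)c2c(c1O)C(=O)CC(c1ccc(O)cc1)O2
F6 | step 6 | 5-methylhex-4-enal | CC(C)=CCCC=O
F7 | step 6 | 4-[(1E)-5-methylhexa-1,4-dien-1-yl]morpholine | CC(C)=CC/C=C/N1CCOCC1
F8 | step 6 | 5-methyl-2-{[(2S)-4-oxo-2-[4-(triisopropylsilyloxy)phenyl]-3,4-dihydro-2H-pyran-6-yl]carbonyl}hex-4-enal | CC(C)=CCC(C=O)C(=O)C1=CC(=O)C[C@@H](c2ccc(O[Si](C(C)C)(C(C)C)C(C)C)cc2)O1
F9 | step 3 | (1S)-3-methyl-1-[4-(triisopropylsilyloxy)phenyl]but-3-en-1-ol | CC(=C)C[C@@H](c1ccc(O[Si](C(C)C)(C(C)C)C(C)C)cc1)O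
F10 | step 3 | (1S)-3-methyl-1-(triethylsilyloxy)-1-[4-(triisopropylsilyloxy)phenyl]but-3-ene | CC(=C)C[C@@H](c1ccc(O[Si](C(C)C)(C(C)C)C(C)C)cc1)O[Si](CC)(CC)CC
F11 | step 3 | (4S)-4-(triethylsilyloxy)-4-[4-(triisopropylsilyloxy)phenyl]butan-2-one | CC(=O)C[C@@H](c1ccc(O[Si](C(C)C)(C(C)C)C(C)C)cc1)O[Si](CC)(CC)CC
F12 | step 3 | ethyl (2Z,6S)-2-hydroxy-4-oxo-6-(triethylsilyloxy)-6-[4-(triisopropylsilyloxy)phenyl]hex-2-enoate | CCOC(=O)/C(O)=C/C(=O)C[C@@H](c1ccc(O[Si](C(C)C)(C(C)C)C(C)C)cc1)O[Si](CC)(CC)CC
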